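Is this flask still moving when you read it at 2.5 d, and how do its products divide?

starting material 10 mM; coupling partner 0.600 equiv; protic impurity 2.00 mM; catalyst 0.44 mol%; time 2.5 d

    starting material + coupling partner ⇌ target (K1 = 680 M⁻¹, k1 = 0.0258 M⁻¹ s⁻¹)
    starting material + coupling partner ⇌ isomer of the product (K2 = 480 M⁻¹, k2 = 5.94 × 10⁻⁴ M⁻¹ s⁻¹)
    target + catalyst ⇌ isomer of the product + catalyst, rate k3*[catalyst]*[target] forward; the back reaction follows from the equilibrium constant (k3 = 0.0927 M⁻¹ s⁻¹)
    catalyst ⇌ dormant form (K4 = 0.530, k4 = 2.80 × 10⁻⁵ s⁻¹)
    coupling partner + catalyst + target → catalyst + over-reaction product (k5 = 11.2 M⁻² s⁻¹)
    starting material + protic impurity → quenched substrate (k6 = 0.00487 M⁻¹ s⁻¹)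

- at 2.5 d, what has stopped the reaction, if anything has (no working catalyst is left / forward and back rates have come level / the coupling partner has run out first / all of the starting material has reacted / it is still moving)
- conversion of starting material at 2.5 d
- amount of target at 2.5 d, in percent of the starting material charged
- amount of isomer of the product at 2.5 d, in percent of the starting material charged
- amount of over-reaction product at 2.5 d, in percent of the starting material charged

- the reaction counts as stopped when no species that holds the starting material changes by six tenths of a point or more over the second half of the time
- run time (flask): 2.5 d

My own reckoning goes after one number: the isomer's share of the pair, meaning c(isomer of the product) over c(target) plus c(isomer of the product). In this flask the starting material has a forward half-life of 1.24 h with the coupling partner as charged, so the target comes to stand level with them early. Control then passes to something slower. The catalyst exchanges with its dormant form with a relaxation half-life of 0.0993 d, leaving 65.4% of it working, which is 0.0288 mM. Multiplied by the rate constant of the isomerisation, this gives a pseudo-first-order constant of 0.230 d⁻¹ from target to isomer. The uncatalysed second step draws on the same starting material and coupling partner, whose product stands at c(target) over the first equilibrium constant, so it acts as a further route of 0.0755 d⁻¹. Both routes run back and end at the same ratio, an end share of 41.4%. The pair clock, the half-life with which the share closes on that end value, is 0.938 d, which is longer than the first step's time.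

That gives two ways to the share at 2.5 d. The clock runs 2.67 half-lives and gives 34.9%. Counting the forward flow alone gives 76.5%, more than the end share, so that way cheats by leaving out the back reactions, and I keep the clock. Over the second half of the time the share still moves by 9.9 percentage points. The isomer therefore passes the stopping mark of 0.600 point if the pair stays at 6.06% of the charge or more over that time. With the first equilibrium constant times the starting concentration at 6.8, I expect it to hold much more, so I call this flask still moving.

The forecast says it is still moving, with conversion 65%, target 28%, isomer 14% and over-reaction product 3.2%, on the grounds that “target-to-isomer relaxation takes more than a day”. Its figures put the share at 33.3%, against my 34.9%.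

The simulated flask at 2.5 d reads it is still moving, with conversion 65.1%, target 27.1%, isomer 15.2% and over-reaction product 3.14%, all within the forecast's margins. The same flask with 2.40 equiv of coupling partner shows what it takes to break the forecast: conversion 96.6% and over-reaction product 42.3%. In the flask as charged, the share reads 35.9% against the clock's 34.9%. Read at 25 h, the same flask gives a clock share of 22.2% and a reading of 23.7%.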